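Everything rests on disconnecting the O1–C2 bond of the pyran ring. In the target, O1 ends on a CH2 (C2) while C3, the only stereocentre, carries just H and the quinone ring (ring B): the signature of anti-Markovnikov addition of the C8a phenol of ring A across a C2=C3 1,1-disubstituted alkene. One photoredox operation on a 6-(2-arylallyl)phenol should close the pyran ring (6-endo) and set C3 by enantioselective hydrogen-atom transfer from a chiral thiol. The precursor, made by aromatic Claisen rearrangement, carries ring B as a bis(methoxymethyl)-protected hydroquinone and the C8 oxygen as a methoxymethyl ether; acid unmasking and Ag2O oxidation then give the quinone.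

Key step: step 9

Remark (assumption): the stereocentre is (3S) as drawn (CIP order C2 > ring-B carbon > C4 > H). Which enantiomer of the thiol catalyst gives (3S) must be found by experiment; the mirror-image catalyst is used if the first gives (3R).

Remark (design): the three oxygens that must stay masked in the key step are methoxymethyl (MOM) acetals rather than benzyl ethers. MOM has no weak benzylic C–H that the C3 radical or a thiyl radical could abstract, its acetal oxygens are hydrogen-bond acceptors next to C3, and it directs ortho-lithiation so ring B needs no halogenation step.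

Step 1
Reactants: 1 2,3-dimethoxyphenol
Product: 2 2,3-dimethoxy-1,4-benzoquinone
Conditions: (KSO3)2NO (2.2 equiv), KH2PO4, H2O/acetone, 0 °C to rt
Reagents that add atoms: potassium nitrosodisulfonate, [O]N(S(=O)(=O)[O-])S(=O)(=O)[O-].[K+].[K+]
Why: Teuber oxidation, in which the nitrosodisulfonate radical converts a phenol with a free para position (C4) selectively into the para-quinone.

Step 2
Reactants: 2 2,3-dimethoxy-1,4-benzoquinone
Product: 4 1,4-bis(methoxymethoxy)-2,3-dimethoxybenzene, via 2,3-dimethoxybenzene-1,4-diol 3 (not isolated)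
Conditions: H2 (1 atm), 10% Pd/C, THF, rt; then Ar, iPr2NEt, MOMCl, 0 °C to rt
Reagents that add atoms: chloromethyl methyl ether (MOMCl), COCCl
Why: catalytic hydrogenation of the quinone followed by O-alkylation (acetal formation) of the air-sensitive hydroquinone in the same flask should give the base-stable bis-acetal.

Step 3
Reactants: 4 1,4-bis(methoxymethoxy)-2,3-dimethoxybenzene
Product: 6 2-chloro-1-[3,4-dimethoxy-2,5-bis(methoxymethoxy)phenyl]ethan-1-one, via ring-B aryllithium 5 (not isolated)
Conditions: n-BuLi (1.05 equiv), TMEDA, THF, 0 °C; then ClCH2C(O)N(OMe)Me, −78 to −20 °C; aq. NH4Cl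
Reagents that add atoms: 2-chloro-N-methoxy-N-methylacetamide, CON(C)C(=O)CCl
Why: directed ortho-metalation next to the methoxymethoxy group (the two ring C–H positions are equivalent) followed by Weinreb-amide acylation, which stops at the ketone and should deliver the α-chloroketone.

Step 4
Reactants: 7 2-hydroxy-3,4-dimethoxybenzaldehyde
Product: 8 3,4-dimethoxy-2-(methoxymethoxy)benzaldehyde
Conditions: MOMCl, iPr2NEt, CH2Cl2, 0 °C to reflux
Reagents that add atoms: chloromethyl methyl ether (MOMCl), COCCl
Why: O-alkylation of the phenol with the α-chloro ether (Williamson-type acetal formation) masks the oxygen that becomes the C8 hydroxyl.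

Step 5
Reactants: 8 3,4-dimethoxy-2-(methoxymethoxy)benzaldehyde
Product: 10 3,4-dimethoxy-2-(methoxymethoxy)phenol, via aryl formate 9 (not isolated)
Conditions: mCPBA, CH2Cl2, 0 °C to rt; aq. NaHCO3/Na2S2O3 wash; crude formate, K2CO3 (cat.), MeOH, rt
Reagents that add atoms: 3-chloroperoxybenzoic acid (mCPBA), OOC(=O)c1cccc(Cl)c1
Why: Baeyer–Villiger (Dakin-type) oxidation, in which the electron-rich aryl group migrates to oxygen and the resulting formate is transesterified by methanol to the phenol.

Step 6
Reactants: 6 2-chloro-1-[3,4-dimethoxy-2,5-bis(methoxymethoxy)phenyl]ethan-1-one; 10 3,4-dimethoxy-2-(methoxymethoxy)phenol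
Product: 11 1-[3,4-dimethoxy-2,5-bis(methoxymethoxy)phenyl]-2-[3,4-dimethoxy-2-(methoxymethoxy)phenoxy]ethan-1-one
Conditions: K2CO3, KI (cat.), acetone, 50 °C
Reagents that add atoms: none
Why: Williamson ether synthesis, an SN2 displacement of the activated α-chloroketone chloride by the phenoxide, joins the two rings.

Step 7
Reactants: 11 1-[3,4-dimethoxy-2,5-bis(methoxymethoxy)phenyl]-2-[3,4-dimethoxy-2-(methoxymethoxy)phenoxy]ethan-1-one
Product: 12 1-{3-[3,4-dimethoxy-2-(methoxymethoxy)phenoxy]prop-1-en-2-yl}-3,4-dimethoxy-2,5-bis(methoxymethoxy)benzene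
Conditions: Ph3PCH3Br, KOtBu, THF, 0 °C to rt
Reagents that add atoms: methyltriphenylphosphonium bromide, C[P+](c1ccccc1)(c1ccccc1)c1ccccc1.[Br-]
Why: Wittig methylenation of the aryl ketone with the non-stabilised ylide should give the aryl 2-arylallyl ether.

Step 8
Reactants: 12 1-{3-[3,4-dimethoxy-2-(methoxymethoxy)phenoxy]prop-1-en-2-yl}-3,4-dimethoxy-2,5-bis(methoxymethoxy)benzene
Product: 13 6-{2-[3,4-dimethoxy-2,5-bis(methoxymethoxy)phenyl]prop-2-en-1-yl}-3,4-dimethoxy-2-(methoxymethoxy)phenol
Conditions: PhNEt2, 190 °C, sealed tube, Ar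
Reagents that add atoms: none
Why: aromatic Claisen rearrangement, a [3,3]-sigmatropic shift into the only free ortho position (the other ortho carbon carries the acetal, the para carbon a methoxy group) followed by tautomerisation; the 2-substituted allyl unit is symmetric, and the amine solvent suppresses acid-catalysed Markovnikov cyclisation.

Step 9
Reactants: 13 6-{2-[3,4-dimethoxy-2,5-bis(methoxymethoxy)phenyl]prop-2-en-1-yl}-3,4-dimethoxy-2-(methoxymethoxy)phenol
Product: 14 (3S)-3-[3,4-dimethoxy-2,5-bis(methoxymethoxy)phenyl]-6,7-dimethoxy-8-(methoxymethoxy)-3,4-dihydro-2H-chromene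
Conditions: 9-mesityl-3,6-di-tert-butyl-10-phenylacridinium tetrafluoroborate (5 mol%), chiral cysteine-peptide thiol (20 mol%), 2,6-lutidine (20 mol%), 1,2-dichloroethane, 455 nm LEDs, −20 °C, Ar, slow addition of 13
Reagents that add atoms: none
Why: Proposed new method: the strongly oxidising excited acridinium (roughly +2 V vs SCE) should oxidise the electron-rich 2-arylpropene unit of 13 to its radical cation, the ring-A phenol oxygen attacks the unsubstituted alkene terminus (6-endo-trig, forming O1–C2 and closing the pyran ring) because only this mode leaves a tertiary, aryl-stabilised radical at C3, and lutidine removes the oxonium proton. The chiral thiol then delivers a hydrogen atom to the planar C3 radical, and the thiyl radical is reduced by the acridine radical and reprotonated, so both catalysts turn over with no net redox change. The closest known reaction types are the racemic acridinium/thiol anti-Markovnikov hydroetherification of alkenols and thiol-catalysed enantioselective hydrogen-atom transfer to prochiral carbon radicals with peptide or sugar thiols; their merger on a phenol-tethered 1,1-disubstituted styrene is untested. The C3 stereocentre is set under catalyst control by the chiral thiol, (3S) arising from hydrogen delivery to the Re face of the radical (C2 > aryl > C4). Regioselectivity (anti-Markovnikov, 6-endo over 5-exo) is secured by the aryl group on C3, and chemoselectivity by the single free OH, the ring-B oxygens being acetals. Face selectivity is the unproven element; it is supported by the acetal oxygens on O8 and O2' that flank C3 as hydrogen-bond acceptors for the catalyst, by the absence of weak C–H bonds within reach of the C3 radical, and by slow addition of 13 so that its phenolic O–H cannot compete as an achiral hydrogen donor.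

Step 10
Reactants: 14 (3S)-3-[3,4-dimethoxy-2,5-bis(methoxymethoxy)phenyl]-6,7-dimethoxy-8-(methoxymethoxy)-3,4-dihydro-2H-chromene
Product: 15 5-[(3S)-8-hydroxy-6,7-dimethoxy-3,4-dihydro-2H-chromen-3-yl]-2,3-dimethoxybenzene-1,4-diol
Conditions: HCl (2 M in MeOH), THF, 40 °C, degassed, Ar
Reagents that add atoms: none
Why: acid-catalysed acetal exchange with methanol (transacetalisation) should remove all three aryl MOM groups, leaving the methyl ethers, the chroman ring and the non-acidic benzylic C3–H untouched.

Step 11
Reactants: 15 5-[(3S)-8-hydroxy-6,7-dimethoxy-3,4-dihydro-2H-chromen-3-yl]-2,3-dimethoxybenzene-1,4-diol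
Product: 16 5-[(3S)-8-hydroxy-6,7-dimethoxy-3,4-dihydro-2H-chromen-3-yl]-2,3-dimethoxycyclohexa-2,5-diene-1,4-dione (target)
Conditions: Ag2O, Na2SO4, Et2O, rt, dark
Reagents that add atoms: none
Why: hydroquinone-to-quinone oxidation, for which Ag2O is a mild neutral two-electron oxidant that should take the para-dihydroxy ring selectively over the ring-A monophenol and leave C3 unchanged.

Compound list
1 | 2,3-dimethoxyphenol | COc1cccc(O)c1OC | starting material
2 | 2,3-dimethoxy-1,4-benzoquinone | COC1=C(OC)C(=O)C=CC1=O | intermediate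
3 | 2,3-dimethoxybenzene-1,4-diol | COc1c(O)ccc(O)c1OC | intermediate
4 | 1,4-bis(methoxymethoxy)-2,3-dimethoxybenzene | COCOc1ccc(OCOC)c(OC)c1OC | intermediate
5 | [3,4-dimethoxy-2,5-bis(methoxymethoxy)phenyl]lithium | [Li]c1cc(OCOC)c(OC)c(OC)c1OCOC | intermediate
6 | 2-chloro-1-[3,4-dimethoxy-2,5-bis(methoxymethoxy)phenyl]ethan-1-one | ClCC(=O)c1cc(OCOC)c(OC)c(OC)c1OCOC | intermediate
7 | 2-hydroxy-3,4-dimethoxybenzaldehyde | COc1ccc(C=O)c(O)c1OC | starting material
8 | 3,4-dimethoxy-2-(methoxymethoxy)benzaldehyde | COCOc1c(C=O)ccc(OC)c1OC | intermediate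
9 | 3,4-dimethoxy-2-(methoxymethoxy)phenyl formate | COCOc1c(OC=O)ccc(OC)c1OC | intermediate
10 | 3,4-dimethoxy-2-(methoxymethoxy)phenol | COCOc1c(O)ccc(OC)c1OC | intermediate
11 | 1-[3,4-dimethoxy-2,5-bis(methoxymethoxy)phenyl]-2-[3,4-dimethoxy-2-(methoxymethoxy)phenoxy]ethan-1-one | COCOc1c(OCC(=O)c2cc(OCOC)c(OC)c(OC)c2OCOC)ccc(OC)c1OC | intermediate
12 | 1-{3-[3,4-dimethoxy-2-(methoxymethoxy)phenoxy]prop-1-en-2-yl}-3,4-dimethoxy-2,5-bis(methoxymethoxy)benzene | C=C(COc1ccc(OC)c(OC)c1OCOC)c1cc(OCOC)c(OC)c(OC)c1OCOC | intermediate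
13 | 6-{2-[3,4-dimethoxy-2,5-bis(methoxymethoxy)phenyl]prop-2-en-1-yl}-3,4-dimethoxy-2-(methoxymethoxy)phenol | C=C(Cc1cc(OC)c(OC)c(OCOC)c1O)c1cc(OCOC)c(OC)c(OC)c1OCOC | intermediate
14 | (3S)-3-[3,4-dimethoxy-2,5-bis(methoxymethoxy)phenyl]-6,7-dimethoxy-8-(methoxymethoxy)-3,4-dihydro-2H-chromene | COc1c(OC)c(OCOC)cc([C@H]2COc3c(cc(OC)c(OC)c3OCOC)C2)c1OCOC | intermediate
15 | 5-[(3S)-8-hydroxy-6,7-dimethoxy-3,4-dihydro-2H-chromen-3-yl]-2,3-dimethoxybenzene-1,4-diol | COc1c(OC)c(O)cc([C@H]2COc3c(cc(OC)c(OC)c3O)C2)c1O | intermediate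
16 | 5-[(3S)-8-hydroxy-6,7-dimethoxy-3,4-dihydro-2H-chromen-3-yl]-2,3-dimethoxycyclohexa-2,5-diene-1,4-dione | COC1=C(OC)C(=O)C([C@H]2COc3c(cc(OC)c(OC)c3O)C2)=CC1=O | target

Total step count: 11. Longest linear sequence: 9 steps (steps 1, 2, 3, 6, 7, 8, 9, 10, 11).

Steps most likely to fail

Step 9 (proposed new method). Three processes may defeat it:
- The electron hole may sit on the polyalkoxy arenes or the phenol and return by back electron transfer without C–O bond formation.
- Hydrogen may reach the C3 radical with poor facial selectivity, or from an achiral donor such as the phenol O–H of unreacted substrate.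
- The thiyl radical may re-abstract the C3 hydrogen and erode the enantiomeric purity.

Fallback, known chemistry only, setting out from 13 and returning at 14. Hydroboration of 13 with 9-BBN (2.2 equiv, THF; the phenol is borylated in passing) should give the bis(9-borabicyclononyl) adduct F1. Oxidation in the same flask (NaBO3·4H2O, THF/H2O) should give the racemic 3-hydroxypropyl phenol F2. Mitsunobu ring closure (PPh3, DIAD, THF) forms the same O1–C2 bond by SN2 and should give the racemic chroman F3. The (3S) enantiomer 14 is then separated by preparative chromatography on a chiral stationary phase.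

Step 8. At 190 °C the liberated phenol may add across the electron-rich styrene in the Markovnikov sense (dihydrobenzofuran formation), or the styrene may oligomerise.

Fallback, setting out from 10 and 4 and returning at 13; the aryl-substituted alkene is absent during heating. O-Alkylation of 10 with 2,3-dibromopropene (K2CO3, acetone) should give the 2-bromoallyl ether F4. Its Claisen rearrangement (PhNEt2, 190 °C) should give the 6-(2-bromoallyl)phenol F5. Separately, 4 is lithiated to 5 as in step 3 and quenched with 2-isopropoxy-4,4,5,5-tetramethyl-1,3,2-dioxaborolane to give the ring-B pinacol boronate F6. Suzuki–Miyaura coupling of F5 with F6 (Pd(PPh3)4, K3PO4, dioxane/H2O, 80 °C) should give 13.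

Step 7. The basic ylide may enolise the α-aryloxy ketone next to the hindered carbonyl instead of adding to it, returning ketone or aldol products.

Fallback, setting out from 11 and returning at 12. Addition of the weakly basic organocerium reagent from Me3SiCH2MgCl and CeCl3 (THF, −78 °C) should give the racemic β-hydroxysilane F7. Peterson elimination (KH, THF, 0 °C) should then give 12.

Further compounds
F1 | step 9 | 9-{3-[2-(9-borabicyclo[3.3.1]nonan-9-yloxy)-4,5-dimethoxy-3-(methoxymethoxy)phenyl]-2-[3,4-dimethoxy-2,5-bis(methoxymethoxy)phenyl]propyl}-9-borabicyclo[3.3.1]nonane (racemic) | C(B1C2CCCC1CCC2)C(Cc3cc(OC)c(OC)c(OCOC)c3OB4C5CCCC4CCC5)c6cc(OCOC)c(OC)c(OC)c6OCOC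
F2 | step 9 | 6-{2-[3,4-dimethoxy-2,5-bis(methoxymethoxy)phenyl]-3-hydroxypropyl}-3,4-dimethoxy-2-(methoxymethoxy)phenol (racemic) | OCC(Cc1cc(OC)c(OC)c(OCOC)c1O)c1cc(OCOC)c(OC)c(OC)c1OCOC
F3 | step 9 | racemic 3-[3,4-dimethoxy-2,5-bis(methoxymethoxy)phenyl]-6,7-dimethoxy-8-(methoxymethoxy)-3,4-dihydro-2H-chromene | COc1c(OC)c(OCOC)cc(C2COc3c(cc(OC)c(OC)c3OCOC)C2)c1OCOC
F4 | step 8 | 1-[(2-bromoprop-2-en-1-yl)oxy]-3,4-dimethoxy-2-(methoxymethoxy)benzene | C=C(Br)COc1ccc(OC)c(OC)c1OCOC
F5 | step 8 | 6-(2-bromoprop-2-en-1-yl)-3,4-dimethoxy-2-(methoxymethoxy)phenol | C=C(Br)Cc1cc(OC)c(OC)c(OCOC)c1O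
F6 | step 8 | 2-[3,4-dimethoxy-2,5-bis(methoxymethoxy)phenyl]-4,4,5,5-tetramethyl-1,3,2-dioxaborolane | CC1(C)OB(OC1(C)C)c1cc(OCOC)c(OC)c(OC)c1OCOC
F7 | step 7 | 2-[3,4-dimethoxy-2,5-bis(methoxymethoxy)phenyl]-1-[3,4-dimethoxy-2-(methoxymethoxy)phenoxy]-3-(trimethylsilyl)propan-2-ol (racemic) | C[Si](C)(C)CC(O)(COc1ccc(OC)c(OC)c1OCOC)c1cc(OCOC)c(OC)c(OC)c1OCOC
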